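**Retrosynthetic overview**

1. The target 20 is a (2S)-flavanone; the last disconnection removes the O5 tert-butyldimethylsilyl and O7 triisopropylsilyl ethers from 19.
2. Key disconnection: the C2–C3 bond of ring C, made by an enantioselective intramolecular rhodium-carbenoid C–H insertion of diazoketone 18 (carbenoid at C3, next to the C4 ketone on ring A) into the O1–CH2 group of a para-alkoxybenzyl ether. Rings A and B are bought as arenes; ring C is the only ring formed.
3. Enabling feature: the C2–H bond is flanked by the lone pairs of O1 and by the electron-rich 4-prenyloxyphenyl ring B (a hydridic, doubly activated C–H). It lies 1,6 to C3 across O1–C8a–C4a–C4, and the 1,5-position is O1, so no competing C–H exists.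
4. The C8 prenyl group is placed by a Eu(fod)3-catalysed para-Claisen–Cope rearrangement of the O5 prenyl ether (C8 is para to O5), after ring B and C2 have been attached to O1 in one piece by Mitsunobu etherification.
5. Ring A is differentiated from 2,4,6-trihydroxyacetophenone: O7 is silylated first (most acidic OH), then O1 and O5 of the symmetric diol are distinguished by two successive Mitsunobu reactions.

Key step: step 8

Assumption: the sense of induction of Rh2(PTTL)4 at C2 cannot be predicted with certainty for this substrate; the catalyst enantiomer to be used is the one that delivers (2S)-19.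

**Route**

Step 1
Reactants: 1 2,4,6-trihydroxyacetophenone; 2 triisopropylsilyl chloride
Product: 3 1-[2,6-dihydroxy-4-(triisopropylsilyloxy)phenyl]ethanone
Conditions: 2 (1.05 equiv), imidazole, DMF, 0 °C
Reagents that add atoms: triisopropylsilyl chloride (2), CC(C)[Si](Cl)(C(C)C)C(C)C
Why: Silyl ether formation: the 4-hydroxyl, para to the acetyl group, is the most acidic and the only one not held in a hydrogen bond to the carbonyl group, so one equivalent of the bulky silyl chloride should react there.

Step 2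
Reactants: 4 4-hydroxybenzyl alcohol; 5 prenyl bromide (1-bromo-3-methylbut-2-ene)
Product: 6 [4-(3-methylbut-2-enyloxy)phenyl]methanol
Conditions: K2CO3, acetone, reflux
Reagents that add atoms: prenyl bromide (5), CC(C)=CCBr
Why: Williamson ether synthesis: carbonate deprotonates only the phenol, whose phenoxide displaces the allylic bromide, while the benzylic alcohol stays free.

Step 3
Reactants: 3 1-[2,6-dihydroxy-4-(triisopropylsilyloxy)phenyl]ethanone; 6 [4-(3-methylbut-2-enyloxy)phenyl]methanol
Product: 7 1-[2-hydroxy-6-{[4-(3-methylbut-2-enyloxy)phenyl]methoxy}-4-(triisopropylsilyloxy)phenyl]ethanone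
Conditions: 6 (1.0 equiv), PPh3, DIAD, THF, 0 °C to rt
Reagents that add atoms: none
Why: Mitsunobu etherification: the phenol (made acidic by the ortho acyl group) displaces the activated benzylic alcohol under neutral conditions that spare the aryl silyl ether, and one equivalent of 6 should stop at the mono-ether because the remaining hydroxyl is then locked in a strong hydrogen bond to the carbonyl group.

Step 4
Reactants: 7 1-[2-hydroxy-6-{[4-(3-methylbut-2-enyloxy)phenyl]methoxy}-4-(triisopropylsilyloxy)phenyl]ethanone; 8 prenol (3-methylbut-2-en-1-ol)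
Product: 9 1-[2-(3-methylbut-2-enyloxy)-6-{[4-(3-methylbut-2-enyloxy)phenyl]methoxy}-4-(triisopropylsilyloxy)phenyl]ethanone
Conditions: PPh3, DIAD, THF, rt
Reagents that add atoms: prenol (8), CC(C)=CCO
Why: Mitsunobu etherification of the chelated phenol with the primary allylic alcohol should give the O-prenyl ether without the C-prenylation and base-induced side reactions of an alkylation with prenyl bromide.

Step 5
Reactants: 9 1-[2-(3-methylbut-2-enyloxy)-6-{[4-(3-methylbut-2-enyloxy)phenyl]methoxy}-4-(triisopropylsilyloxy)phenyl]ethanone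
Product: 12 1-[6-hydroxy-3-(3-methylbut-2-enyl)-2-{[4-(3-methylbut-2-enyloxy)phenyl]methoxy}-4-(triisopropylsilyloxy)phenyl]ethanone, via ortho-dienone 10 (not isolated), via para-dienone 11 (not isolated)
Conditions: Eu(fod)3 (10 mol%), CHCl3, 60 °C, sealed tube
Reagents that add atoms: none
Why: Para-Claisen–Cope rearrangement: trivalent europium chelates the carbonyl oxygen and the neighbouring prenyl ether oxygen and thereby accelerates the aromatic Claisen [3,3]-shift to ortho-dienone 10, whose Cope [3,3]-shift to the para carbon (between the benzylic ether and the silyl ether) gives para-dienone 11 and, after enolisation, phenol 12 with an unrearranged prenyl group, while the non-chelating prenyl ether on ring B should stay untouched at 60 °C.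

Step 6
Reactants: 12 1-[6-hydroxy-3-(3-methylbut-2-enyl)-2-{[4-(3-methylbut-2-enyloxy)phenyl]methoxy}-4-(triisopropylsilyloxy)phenyl]ethanone; 13 tert-butyldimethylsilyl chloride
Product: 14 1-[6-(tert-butyldimethylsilyloxy)-3-(3-methylbut-2-enyl)-2-{[4-(3-methylbut-2-enyloxy)phenyl]methoxy}-4-(triisopropylsilyloxy)phenyl]ethanone
Conditions: 13, imidazole, DMAP (cat.), DMF, rt to 40 °C
Reagents that add atoms: tert-butyldimethylsilyl chloride (13), CC(C)(C)[Si](C)(C)Cl
Why: Silyl ether formation: the freed hydroxyl next to the acetyl group is capped with a bulky group that has no α-C–H and a poorly basic oxygen, so that it cannot intercept the carbenoid of step 8 by O–H insertion, C–H insertion or ylide formation.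

Step 7
Reactants: 14 1-[6-(tert-butyldimethylsilyloxy)-3-(3-methylbut-2-enyl)-2-{[4-(3-methylbut-2-enyloxy)phenyl]methoxy}-4-(triisopropylsilyloxy)phenyl]ethanone; 15 2,2,2-trifluoroethyl trifluoroacetate; 16 4-acetamidobenzenesulfonyl azide
Product: 18 2-diazo-1-[6-(tert-butyldimethylsilyloxy)-3-(3-methylbut-2-enyl)-2-{[4-(3-methylbut-2-enyloxy)phenyl]methoxy}-4-(triisopropylsilyloxy)phenyl]ethanone, via trifluoroacetyl diketone 17 (not isolated)
Conditions: LiN(SiMe3)2, THF, −78 °C; 15; 5% aq. HCl quench; then 16, Et3N, H2O (1 equiv), MeCN, rt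
Reagents that add atoms: 2,2,2-trifluoroethyl trifluoroacetate (15), O=C(OCC(F)(F)F)C(F)(F)F (its CF3CO group is carried only by 17); 4-acetamidobenzenesulfonyl azide (16), CC(=O)Nc1ccc(cc1)S(=O)(=O)N=[N+]=[N-]
Why: Detrifluoroacetylative (Regitz-type) diazo transfer: the kinetic lithium enolate is C-acylated to the 1,3-diketone 17, which is acidic enough to accept the diazo group from the sulfonyl azide under mild amine conditions and then loses the trifluoroacetyl group as the N-sulfonyl trifluoroacetamide.

Step 8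
Reactants: 18 2-diazo-1-[6-(tert-butyldimethylsilyloxy)-3-(3-methylbut-2-enyl)-2-{[4-(3-methylbut-2-enyloxy)phenyl]methoxy}-4-(triisopropylsilyloxy)phenyl]ethanone
Product: 19 (2S)-5-(tert-butyldimethylsilyloxy)-8-(3-methylbut-2-enyl)-2-[4-(3-methylbut-2-enyloxy)phenyl]-7-(triisopropylsilyloxy)-2,3-dihydrochromen-4-one
Conditions: Rh2(PTTL)4 [dirhodium tetrakis(N-phthaloyl-tert-leucinate)] (2 mol%, whichever enantiomer leads to the 2S product), CH2Cl2, 0 °C, slow addition of 18 (final 0.01 M)
Reagents that add atoms: none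
Why: Rh2(PTTL)4, a divalent rhodium dimer, extrudes N2 from 18 to give an electrophilic rhodium carbenoid at C3, which inserts in a concerted, asynchronous three-centre (hydride-transfer-like) transition state into one C–H bond of the benzylic ether carbon that becomes C2. The closest known reaction type is the chiral dirhodium-tetracarboxylate-catalysed intramolecular C–H insertion of 2-alkoxyaryl α-diazoketones at the ether α-carbon, which delivers 2-substituted chroman-4-ones. Ring C is closed as a six-membered ring by 1,6-insertion, with C3 and C2 both becoming ring members; no C–H bond is available in the otherwise preferred 1,5-position, which is occupied by O1. The C2 stereocentre is set by the catalyst, whose chiral carboxylate wall selects one of the two enantiotopic benzylic hydrogens (see the assumption on the catalyst enantiomer). The step needs C–H insertion to win over oxonium-ylide formation at O1 with [1,2]-benzyl shift and over reaction at the other ortho oxygen; the first is secured by the doubly activated, hydridic C2–H (α to O1 and benzylic to the para-alkoxyphenyl ring B) and by the low basicity and steric shielding of the aryl ether oxygen O1 between the acyl group and the C8 prenyl group, the second by the bulky silyl ether at O5, which carries no α-C–H. Cyclopropanation is excluded for the C8 prenyl group by its meta relationship to the acyl-bearing carbon and for the ring-B prenyl ether by distance, and slow addition at high dilution suppresses intermolecular paths.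

Step 9
Reactants: 19 (2S)-5-(tert-butyldimethylsilyloxy)-8-(3-methylbut-2-enyl)-2-[4-(3-methylbut-2-enyloxy)phenyl]-7-(triisopropylsilyloxy)-2,3-dihydrochromen-4-one
Product: 20 (2S)-5,7-dihydroxy-8-(3-methylbut-2-enyl)-2-[4-(3-methylbut-2-enyloxy)phenyl]-2,3-dihydrochromen-4-one
Conditions: Bu4NF (2.5 equiv), AcOH (2.5 equiv), THF, 0 °C to rt
Reagents that add atoms: none
Why: Fluoride-induced cleavage of both aryl silyl ethers under acetic acid buffering, which keeps the medium from becoming basic enough to open ring C by retro-oxa-Michael reaction (the path to racemisation at C2) and leaves both prenyl groups untouched.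

**Compound list**

1 | 2,4,6-trihydroxyacetophenone | CC(=O)c1c(O)cc(O)cc1O | starting material
2 | triisopropylsilyl chloride | CC(C)[Si](Cl)(C(C)C)C(C)C | starting material
3 | 1-[2,6-dihydroxy-4-(triisopropylsilyloxy)phenyl]ethanone | CC(=O)c1c(O)cc(O[Si](C(C)C)(C(C)C)C(C)C)cc1O | intermediate
4 | 4-hydroxybenzyl alcohol | OCc1ccc(O)cc1 | starting material
5 | prenyl bromide (1-bromo-3-methylbut-2-ene) | CC(C)=CCBr | starting material
6 | [4-(3-methylbut-2-enyloxy)phenyl]methanol | CC(C)=CCOc1ccc(CO)cc1 | intermediate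
7 | 1-[2-hydroxy-6-{[4-(3-methylbut-2-enyloxy)phenyl]methoxy}-4-(triisopropylsilyloxy)phenyl]ethanone | CC(=O)c1c(O)cc(O[Si](C(C)C)(C(C)C)C(C)C)cc1OCc1ccc(OCC=C(C)C)cc1 | intermediate
8 | prenol (3-methylbut-2-en-1-ol) | CC(C)=CCO | starting material
9 | 1-[2-(3-methylbut-2-enyloxy)-6-{[4-(3-methylbut-2-enyloxy)phenyl]methoxy}-4-(triisopropylsilyloxy)phenyl]ethanone | CC(=O)c1c(OCC=C(C)C)cc(O[Si](C(C)C)(C(C)C)C(C)C)cc1OCc1ccc(OCC=C(C)C)cc1 | intermediate
10 | ortho-dienone: 2-acetyl-6-(2-methylbut-3-en-2-yl)-3-{[4-(3-methylbut-2-enyloxy)phenyl]methoxy}-5-(triisopropylsilyloxy)cyclohexa-2,4-dien-1-one (racemic at C6, not isolated) | CC(=O)C1=C(OCc2ccc(OCC=C(C)C)cc2)C=C(O[Si](C(C)C)(C(C)C)C(C)C)C(C(C)(C)C=C)C1=O | intermediate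
11 | para-dienone: 2-acetyl-4-(3-methylbut-2-enyl)-3-{[4-(3-methylbut-2-enyloxy)phenyl]methoxy}-5-(triisopropylsilyloxy)cyclohexa-2,5-dien-1-one (racemic at C4, not isolated) | CC(=O)C1=C(OCc2ccc(OCC=C(C)C)cc2)C(CC=C(C)C)C(O[Si](C(C)C)(C(C)C)C(C)C)=CC1=O | intermediate
12 | 1-[6-hydroxy-3-(3-methylbut-2-enyl)-2-{[4-(3-methylbut-2-enyloxy)phenyl]methoxy}-4-(triisopropylsilyloxy)phenyl]ethanone | CC(=O)c1c(O)cc(O[Si](C(C)C)(C(C)C)C(C)C)c(CC=C(C)C)c1OCc1ccc(OCC=C(C)C)cc1 | intermediate
13 | tert-butyldimethylsilyl chloride | CC(C)(C)[Si](C)(C)Cl | starting material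
14 | 1-[6-(tert-butyldimethylsilyloxy)-3-(3-methylbut-2-enyl)-2-{[4-(3-methylbut-2-enyloxy)phenyl]methoxy}-4-(triisopropylsilyloxy)phenyl]ethanone | CC(=O)c1c(O[Si](C)(C)C(C)(C)C)cc(O[Si](C(C)C)(C(C)C)C(C)C)c(CC=C(C)C)c1OCc1ccc(OCC=C(C)C)cc1 | intermediate
15 | 2,2,2-trifluoroethyl trifluoroacetate | O=C(OCC(F)(F)F)C(F)(F)F | starting material
16 | 4-acetamidobenzenesulfonyl azide | CC(=O)Nc1ccc(cc1)S(=O)(=O)N=[N+]=[N-] | starting material
17 | trifluoroacetyl diketone: 4,4,4-trifluoro-1-[6-(tert-butyldimethylsilyloxy)-3-(3-methylbut-2-enyl)-2-{[4-(3-methylbut-2-enyloxy)phenyl]methoxy}-4-(triisopropylsilyloxy)phenyl]butane-1,3-dione (not isolated) | O=C(CC(=O)C(F)(F)F)c1c(O[Si](C)(C)C(C)(C)C)cc(O[Si](C(C)C)(C(C)C)C(C)C)c(CC=C(C)C)c1OCc1ccc(OCC=C(C)C)cc1 | intermediate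
18 | 2-diazo-1-[6-(tert-butyldimethylsilyloxy)-3-(3-methylbut-2-enyl)-2-{[4-(3-methylbut-2-enyloxy)phenyl]methoxy}-4-(triisopropylsilyloxy)phenyl]ethanone | [N-]=[N+]=CC(=O)c1c(O[Si](C)(C)C(C)(C)C)cc(O[Si](C(C)C)(C(C)C)C(C)C)c(CC=C(C)C)c1OCc1ccc(OCC=C(C)C)cc1 | intermediate
19 | (2S)-5-(tert-butyldimethylsilyloxy)-8-(3-methylbut-2-enyl)-2-[4-(3-methylbut-2-enyloxy)phenyl]-7-(triisopropylsilyloxy)-2,3-dihydrochromen-4-one | CC(C)=CCOc1ccc([C@@H]2CC(=O)c3c(O[Si](C)(C)C(C)(C)C)cc(O[Si](C(C)C)(C(C)C)C(C)C)c(CC=C(C)C)c3O2)cc1 | intermediate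
20 | (2S)-5,7-dihydroxy-8-(3-methylbut-2-enyl)-2-[4-(3-methylbut-2-enyloxy)phenyl]-2,3-dihydrochromen-4-one | CC(C)=CCOc1ccc([C@@H]2CC(=O)c3c(O)cc(O)c(CC=C(C)C)c3O2)cc1 | target

**Step count and risks**

Total step count: 9. Longest linear sequence: 8 steps (steps 1, 3, 4, 5, 6, 7, 8 and 9 from compound 1); step 2 is a one-step side branch.

Steps most likely to fail:

Step 8. The carbenoid may be captured by a lone pair of O1 to form an oxonium ylide that collapses by [1,2]-shift of the benzyl group, or the catalyst may distinguish the two enantiotopic benzylic hydrogens poorly. The fallback sets out from 14 and comes back to the route at 19; it closes ring C at O1–C2 and sets C2 by a catalytic asymmetric conjugate addition.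
- DDQ in CH2Cl2/pH 7 buffer should cleave the para-alkoxybenzyl ether of 14 to 1-[6-(tert-butyldimethylsilyloxy)-2-hydroxy-3-(3-methylbut-2-enyl)-4-(triisopropylsilyloxy)phenyl]ethanone F1.
- Heating F1 with N,N-dimethylformamide dimethyl acetal should give the enaminone (E)-3-(dimethylamino)-1-[6-(tert-butyldimethylsilyloxy)-2-hydroxy-3-(3-methylbut-2-enyl)-4-(triisopropylsilyloxy)phenyl]prop-2-en-1-one F2.
- AcOH in CH2Cl2 should close F2 to the chromone 5-(tert-butyldimethylsilyloxy)-8-(3-methylbut-2-enyl)-7-(triisopropylsilyloxy)chromen-4-one F3.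
- The aryl donor would be made from 4-bromophenol: O-prenylation with 5 (K2CO3, acetone) to 1-bromo-4-(3-methylbut-2-enyloxy)benzene F4, then bromine–lithium exchange (n-BuLi, THF, −78 °C), B(OiPr)3 and mild hydrolysis to [4-(3-methylbut-2-enyloxy)phenyl]boronic acid F5.
- Enantioselective conjugate addition of F5 to F3 should give 19. Conditions: Pd(OCOCF3)2, a divalent palladium salt, with the enantiomer of 4-tert-butyl-2-(pyridin-2-yl)-4,5-dihydrooxazole that delivers the 2S product, NH4PF6, H2O, ClCH2CH2Cl, 60 °C.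

Step 5. The ortho-dienone 10 may enolise before the Cope shift, which would leak material to the 1,1-dimethylallyl regioisomer, or the Lewis acid may ionise the benzylic ether. The fallback sets out from 3 and comes back at 14, replacing the sigmatropic prenyl transfer by a cross-coupling at a position fixed by iodination.
- Mono-silylation of the symmetric diol 3 with 13 (imidazole, DMF) should give 1-[2-(tert-butyldimethylsilyloxy)-6-hydroxy-4-(triisopropylsilyloxy)phenyl]ethanone F6.
- Iodination with N-iodosuccinimide (MeCN, 0 °C) should go ortho to the remaining hydroxyl, the other free position lying between two silyl ethers, to give 1-[6-(tert-butyldimethylsilyloxy)-2-hydroxy-3-iodo-4-(triisopropylsilyloxy)phenyl]ethanone F7.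
- Mitsunobu etherification with 6 (PPh3, DIAD, THF) should give 1-[6-(tert-butyldimethylsilyloxy)-3-iodo-2-{[4-(3-methylbut-2-enyloxy)phenyl]methoxy}-4-(triisopropylsilyloxy)phenyl]ethanone F8.
- Stille coupling of F8 with tributyl(3-methylbut-2-enyl)stannane (Pd(PPh3)4, a zerovalent palladium complex, DMF, 80 °C) should give 14.

Step 7. In the lithium enolate of 14 the ortho silyl group may migrate from the phenolic oxygen to the enolate oxygen, the hindered enolate may be acylated incompletely, or the aryl silyl ether may be lost under the aqueous amine conditions of the diazo transfer. The fallback sets out from 14 and comes back at 18, avoiding both the lithium enolate and the diazo transfer.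
- Soft enolisation (Me3SiOTf, Et3N, CH2Cl2, 0 °C) should give the silyl enol ether 1-[6-(tert-butyldimethylsilyloxy)-3-(3-methylbut-2-enyl)-2-{[4-(3-methylbut-2-enyloxy)phenyl]methoxy}-4-(triisopropylsilyloxy)phenyl]-1-(trimethylsilyloxy)ethene F9.
- N-Bromosuccinimide (THF, −78 °C) should convert F9 into the bromoketone 2-bromo-1-[6-(tert-butyldimethylsilyloxy)-3-(3-methylbut-2-enyl)-2-{[4-(3-methylbut-2-enyloxy)phenyl]methoxy}-4-(triisopropylsilyloxy)phenyl]ethanone F10.
- N,N'-Ditosylhydrazine and DBU (THF, 0 °C) should turn F10 into 18 by substitution and double sulfinate elimination.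

**Further compounds**

F1 | step 8 | 1-[6-(tert-butyldimethylsilyloxy)-2-hydroxy-3-(3-methylbut-2-enyl)-4-(triisopropylsilyloxy)phenyl]ethanone | CC(=O)c1c(O[Si](C)(C)C(C)(C)C)cc(O[Si](C(C)C)(C(C)C)C(C)C)c(CC=C(C)C)c1O
F2 | step 8 | (E)-3-(dimethylamino)-1-[6-(tert-butyldimethylsilyloxy)-2-hydroxy-3-(3-methylbut-2-enyl)-4-(triisopropylsilyloxy)phenyl]prop-2-en-1-one | CN(C)/C=C/C(=O)c1c(O[Si](C)(C)C(C)(C)C)cc(O[Si](C(C)C)(C(C)C)C(C)C)c(CC=C(C)C)c1O
F3 | step 8 | 5-(tert-butyldimethylsilyloxy)-8-(3-methylbut-2-enyl)-7-(triisopropylsilyloxy)chromen-4-one | O=c1ccoc2c(CC=C(C)C)c(O[Si](C(C)C)(C(C)C)C(C)C)cc(O[Si](C)(C)C(C)(C)C)c12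
F4 | step 8 | 1-bromo-4-(3-methylbut-2-enyloxy)benzene | CC(C)=CCOc1ccc(Br)cc1
F5 | step 8 | [4-(3-methylbut-2-enyloxy)phenyl]boronic acid | CC(C)=CCOc1ccc(B(O)O)cc1
F6 | step 5 | 1-[2-(tert-butyldimethylsilyloxy)-6-hydroxy-4-(triisopropylsilyloxy)phenyl]ethanone | CC(=O)c1c(O)cc(O[Si](C(C)C)(C(C)C)C(C)C)cc1O[Si](C)(C)C(C)(C)C
F7 | step 5 | 1-[6-(tert-butyldimethylsilyloxy)-2-hydroxy-3-iodo-4-(triisopropylsilyloxy)phenyl]ethanone | CC(=O)c1c(O)c(I)c(O[Si](C(C)C)(C(C)C)C(C)C)cc1O[Si](C)(C)C(C)(C)C
F8 | step 5 | 1-[6-(tert-butyldimethylsilyloxy)-3-iodo-2-{[4-(3-methylbut-2-enyloxy)phenyl]methoxy}-4-(triisopropylsilyloxy)phenyl]ethanone | CC(=O)c1c(OCc2ccc(OCC=C(C)C)cc2)c(I)c(O[Si](C(C)C)(C(C)C)C(C)C)cc1O[Si](C)(C)C(C)(C)C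
F9 | step 7 | 1-[6-(tert-butyldimethylsilyloxy)-3-(3-methylbut-2-enyl)-2-{[4-(3-methylbut-2-enyloxy)phenyl]methoxy}-4-(triisopropylsilyloxy)phenyl]-1-(trimethylsilyloxy)ethene | C=C(O[Si](C)(C)C)c1c(O[Si](C)(C)C(C)(C)C)cc(O[Si](C(C)C)(C(C)C)C(C)C)c(CC=C(C)C)c1OCc1ccc(OCC=C(C)C)cc1
F10 | step 7 | 2-bromo-1-[6-(tert-butyldimethylsilyloxy)-3-(3-methylbut-2-enyl)-2-{[4-(3-methylbut-2-enyloxy)phenyl]methoxy}-4-(triisopropylsilyloxy)phenyl]ethanone | O=C(CBr)c1c(O[Si](C)(C)C(C)(C)C)cc(O[Si](C(C)C)(C(C)C)C(C)C)c(CC=C(C)C)c1OCc1ccc(OCC=C(C)C)cc1
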